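Conventions: all intermediates carry the decalin locants of the target: C1 (acyl-bearing), C2 (CH3), C3=C4, C4a (OH), C5, C6 (CO2H), C7, C8 (CH3), C8a. Ring A is C1–C4/C4a/C8a and ring B is C4a–C8a. The face of ring B that carries the C8a–C1 bond is called β. Compound numbers are those of the steps and of the list.

## Analysis of the target

The target 44 is a 1H-pyrrole-2,5-dione whose C4 carries an (S)-oct-1-en-3-yl group and whose C3 carries a ketone carbonyl bound to C1 of a cis-fused octahydronaphthalene. It has seven stereocentres: C1 (S), C2 (R), C4a (R), C6 (R), C8 (S), C8a (R) and the side-chain methine (S). On ring B the four carbon substituents (C8a–C1, C8–CH3, C6–CO2H and C4a–C4) all lie on the β face, so the C4a hydroxyl and the C8a hydrogen are α and the fusion is cis; on ring A the acyl group at C1 is trans to the C2 methyl. The sensitive parts are the acylmaleimide (a strong Michael acceptor whose side-chain methine is doubly allylic and vinylogously acidic, with C1–H α to the ketone), the tertiary allylic alcohol at C4a, the free acid and the terminal vinyl group. The synthesis is hard for three reasons: the contiguous centres C2, C1, C8a and C4a end in a carbinol whose oxygen sits on the face opposite to every carbon substituent of ring B; C8a is α to the oxidised C4a and holds its branch axial in the all-cis array, which a free 2-substituted cyclohexanone would not keep; and the carbons on C6 and C8 are alike in position but differ in oxidation level. The strategy rests on the 1,3-cis pair of one-carbon substituents on C6 and C8 flanking C7, with oxidised C4a between C5 and C8a. This is the six-membered ring of bicyclo[3.2.1]oct-6-en-3-one 4 after its etheno bridge has been cut, the bridge carbons becoming the carboxyl and methyl carbons and an equatorial α-substituent becoming the C8a–C1 bond. The maleimide double bond is best introduced last, from a succinimide.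

## Retrosynthetic reasoning

44 ⇒ 42. The ring double bond of the maleimide is removed first. The saturated imide 42 is no Michael acceptor and its side-chain methine is not acidic, so all earlier steps are safer. The forward step must dehydrogenate only between the two imide α-carbons; the carbon bearing the acyl group is the single doubly activated C–H, which fixes where the leaving group enters.

42 ⇒ 41 ⇒ 40 ⇒ 39. The ketone and the carboxyl are taken back to a secondary and a primary alcohol so that one oxidant raises both (40 → 41) and a chlorite oxidation finishes the acid. The C6 carbon travels as a silyl ether because an ester there would be enolised in the Claisen step.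

39 ⇒ 29 + 37. The bond between the carbinol carbon and the imide α-carbon is cut. This divides the molecule into a decalin aldehyde and an imide that each carry their own stereocentres, the most convergent cut available. An aldehyde is chosen over an acid derivative because the hindered, α-branched C1 acyl group would be deprotonated rather than attacked. The forward aldol must use the unsubstituted α-carbon of 37.

37 ⇒ 36 ⇒ 35 ⇒ 33 + 34, and 33 ⇒ 31 + 32, 31 ⇒ 30. The imide ring is opened at an N–C(O) bond and at the bond from the malonate carbon to the acetamide carbon, and the side chain is cut at the bond from its methine to the malonate carbon. An allylic substitution at the substituted terminus of the octenyl unit makes this bond and the only stereocentre of the fragment in one catalytic step.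

29 ⇒ 28 ⇒ 27 ⇒ 26. Ring A is opened at C3=C4. Both alkene carbons are then ends of vinyl groups on C2 and C4a that are cis on ring B, so a ring-closing metathesis has only a six-membered ring to form.

26 ⇒ 24 ⇒ 23. The C4a–vinyl carbinol is taken back to a spiro-epoxide and this to an exocyclic methylene. Adding a vinyl metal to a C4a ketone would look shorter, but the nucleophile would enter anti to the three β substituents and give the trans-fused epimer. Delivering oxygen to the open α face of an alkene sets the carbinol correctly, and the methylene carbon becomes C4.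

23 ⇒ 22 ⇒ 19. The C1–C2 bond is cut by an Ireland–Claisen transform, which forms both stereocentres through one chair transition state from an (E)-butenyl ester. It is placed while C4a is still sp2, so that the two flanks of C8a differ as much as possible.

19 ⇒ 18 ⇒ 16 ⇒ 15 ⇒ 14. The C8 methyl is traced to a selenide and this to a δ-lactone between the C1 carboxyl and the hydroxymethyl on C8. Only that hydroxymethyl can reach the C1 carboxyl in a six-membered ring, so lactonisation tells the two ends of the cleaved bridge apart; opening the lactone at its alkyl carbon then sets the C8 carbon up for reduction and frees the C1 carboxyl for the butenyl ester.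

14 ⇒ 13 ⇒ 12 ⇒ 11 ⇒ 10. Ring B is folded back into the bicycle by rejoining the C6 and C8 carbons as an etheno bridge. The bridge guarantees the cis relation of these carbons. The forward cleavage must spare the exocyclic methylene, which is kept because it stops C8a from epimerising once the bicycle is open.

10 ⇒ 9 ⇒ 8 ⇒ 7 ⇒ 5 ⇒ 4. The methylene is taken back to the ketone and the C8a–C1 bond is cut next to it. Enantioselective deprotonation of the meso ketone 4 decides which α-carbon becomes C8a and hence the absolute configuration, and equilibration on the rigid bicycle places the side chain equatorial, cis to the bridge.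

4 ⇒ 3 ⇒ 1 + 2. The seven-membered ring of 4 is cut at C5–C6 and C8–C8a into a five-carbon diene and a three-carbon oxyallyl unit. This (4+3) disconnection reaches two commodity materials in one step and creates the cis bridgeheads without any control element.

## Alternatives that were turned down

Alternative 1: The C4–C4a bond is cut, giving a ring B cyclohexanone that carries the whole C1–C4 chain on C8a and ends in a (Z)-alkenyl iodide, keto diester A1. In the forward step CrCl2 with catalytic NiCl2 turns the iodide into an alkenylchromium that adds to the C4a ketone and gives the cis-decalin hydroxy diester A2 (Nozaki–Hiyama–Kishi closure). In its favour, the ketone oxygen becomes the C4a hydroxyl directly and the tether can deliver C4 only from the β face. On this centre it is stronger than the chosen route, which spends three steps (methylenation, epoxidation, homologation) for the same result. Against it, A1 is a free cyclohexanone with C8a in its less stable axial arrangement, so every operation between opening ring B and the closure, including the basic olefination that makes the Z-iodide, invites epimerisation. Ketones are also slow partners for alkenylchromium reagents, and a large excess of divalent chromium with competing loss of iodide is to be expected. The cut also leaves open how the all-cis ring B, C1 and C2 are made. The chosen strategy answers that question first and keeps C4a as a non-enolisable methylene while ring B is open.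

Alternative 2: The C1–C8a bond is cut, giving the quinol aldehyde A3. A chiral secondary amine forms the enamine of the side-chain aldehyde, which adds to one of the two diastereotopic enone arms and gives the cis-fused hydroxy decalin A4. In its favour, this is the shortest way to a cis-fused 4a-hydroxy decalin, it is catalytic in the chiral element, and the C4a oxygen and the C4a–C4 bond come from a simple phenol oxidation. On step count to the bicyclic core, and on using a catalytic rather than a stoichiometric chiral reagent, it is stronger than the chosen route. Against it, ring B arrives as a 5-en-7-one with a methyl group on C6. The C7 carbonyl must be removed, the alkene reduced with control at C6, and C8 set by protonation. The C6 methyl must then be oxidised to a carboxyl beside two other methyl groups, which has no selective handle. The C2 centre must also be in the chain beforehand and may oppose the catalyst, and quinols rearrange in acid. The redox corrections would use up the steps saved, whereas the chosen bicycle delivers the C6 and C8 carbons cis and already differentiable.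

Alternative 3: Ring A is cut at C3=C4 while a different bicycle is closed, in which C4 and the future carboxyl carbon form an etheno bridge between C4a and C6: bicyclic alcohol A5. A ruthenium carbene formed at the vinyl group on C2 opens this bridge and closes ring A, giving the decalin A6 with a vinyl group on C6 (ring-rearrangement metathesis). In its favour, one catalytic step builds ring A and opens the bicycle, and the bridge fixes C4 and the C6 carbon cis with the tertiary alcohol already in place. On ring A economy and on the C4a configuration it is stronger than the chosen route. Against it, the C6 vinyl must later be cleaved to a carboxyl in the presence of the C3=C4 alkene. A5 is also not symmetrical: its bridgehead carbinol, the C8a branch and the C8 methyl must each be installed with control, and the C8 methyl no longer comes from the bridge. The rearrangement is an equilibrium driven only by the modest strain of a bicyclo[3.2.1]octene next to a hindered bridgehead carbinol. The chosen route draws both the C6 and C8 carbons from the bridge of a meso ketone made in one step and uses an ordinary ring-closing metathesis.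

Key step: step 1

Assumption: the chiral lithium amide of step 2 and the phosphoramidite of step 19 are each to be used as the enantiomer taken to give the configuration drawn, by analogy with close substrates; if the sense of induction is opposite, the mirror-image reagent is used and nothing else changes.

## Route

Step 1
Reactants: 1 cyclopenta-1,3-diene (freshly cracked from its dimer); 2 1,1,3,3-tetrabromopropan-2-one
Product: 4 bicyclo[3.2.1]oct-6-en-3-one (meso), via dibromo cycloadduct 3 (not isolated)
Conditions: Zn–Cu couple, 1 in excess, dioxane, 0 → 23 °C; then Zn–Cu couple, NH4Cl, MeOH, 23 °C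
Reagents that add atoms: none
Why: Zinc reduces one C–Br bond of 2 to a zinc enolate, which loses bromide to give a dibromo-2-oxidoallyl cation. This cation adds across the termini of the diene in a (4+3) cycloaddition, the known behaviour of oxyallyl cations from polybromoketones with cyclic dienes, forming C5–C6 and C8–C8a. The seven-membered ring (C4a, C5, C6, the two future carboxyl and methyl carbons, C8, C8a) is closed by this two-bond union, concerted or through an allyl cation that collapses on the same face. The two new stereocentres, C6 and C8, are bridgeheads; their cis relation is enforced because both bonds must form on one face of the five-membered ring, so 4 is meso and needs no external control. The bromine configuration in 3 does not matter, since zinc in NH4Cl/MeOH removes both halogens. The step needs (4+3) rather than (3+2) capture and a single addition; the planar s-cis diene, the electrophilic halogen-stabilised cation and the excess of 1 should secure this.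

Step 2
Reactants: 4 bicyclo[3.2.1]oct-6-en-3-one
Product: 5 (1R,5R)-3-(trimethylsilyloxy)bicyclo[3.2.1]octa-2,6-diene
Conditions: lithium (R,R)-bis(1-phenylethyl)amide, LiN[CH(CH3)Ph]2 (from the amine hydrochloride and 2 equiv n-BuLi, so LiCl is present), Me3SiCl (internal quench), THF, −100 °C
Reagents that add atoms: chlorotrimethylsilane, C[Si](C)(C)Cl
Why: Enantioselective deprotonation of a meso bicyclic ketone by a C2-symmetric chiral lithium amide removes one of the two enantiotopic axial α-hydrogens, and the enolate is trapped as it forms. The choice of α-carbon defines the future C8a and with it the absolute configuration of ring B.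

Step 3
Reactants: 5 silyl enol ether; 6 methyl bromoacetate
Product: 9 methyl 2-[(1R,2S,5R)-3-oxobicyclo[3.2.1]oct-6-en-2-yl]acetate (side chain equatorial, cis to the etheno bridge), via lithium enolate 7 (not isolated), via axial keto ester 8 (not isolated)
Conditions: MeLi, THF, 0 °C; 6, DMPU, −78 → −20 °C; then DBU, 23 °C
Reagents that add atoms: none
Why: MeLi cleaves the Si–O bond to the amine-free, regiodefined lithium enolate, which is alkylated (SN2) mainly on the face away from the etheno bridge. DBU then equilibrates C8a through the enol to the more stable equatorial epimer, in which the side chain is cis to the bridge. This cannot racemise the material, because the other α-carbon stays unsubstituted.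

Step 4
Reactants: 9 keto ester
Product: 10 methyl 2-[(1R,2S,5R)-3-methylidenebicyclo[3.2.1]oct-6-en-2-yl]acetate
Conditions: Ph3PCH3Br, KOt-Bu, THF, 0 → 23 °C
Reagents that add atoms: methyltriphenylphosphonium bromide, C[P+](c1ccccc1)(c1ccccc1)c1ccccc1.[Br-]
Why: Wittig methylenation of the ketone (ylides spare methyl esters) removes the enolisable carbonyl before the bicycle is opened, so C8a can no longer epimerise. The new carbon is the future C4.

Step 5
Reactants: 10 diene ester
Product: 11 exo,exo-6,7-diol of 10 (methyl 2-[6,7-dihydroxy-3-methylidenebicyclo[3.2.1]octan-2-yl]acetate, other centres unchanged)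
Conditions: OsO4 (2 mol%), NMO (1.05 equiv), acetone/H2O, 0 °C
Reagents that add atoms: osmium tetroxide, O=[Os](=O)(=O)=O (transfers both oxygens); N-methylmorpholine N-oxide, C[N+]1([O-])CCOCC1 (restores the oxo groups)
Why: Catalytic cis-dihydroxylation is fastest at the strained cis-disubstituted alkene of the bicycle, from its open exo face. The 1,1-disubstituted methylene is flanked by the C8a branch and screened on both faces by the ring, and the limiting amount of co-oxidant should keep it intact.

Step 6
Reactants: 11 diol
Product: 14 cis-fused 7-(hydroxymethyl)-5-methylidenehexahydro-1H-isochromen-3(4H)-one (δ-lactone between the C1 carboxyl and the CH2OH on C8; C6–CH2OH free, β), via dialdehyde 12 (not isolated), via diol ester 13 (not isolated)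
Conditions: NaIO4, THF/pH 7 buffer, 0 °C; then NaBH4, MeOH, −20 °C; then PPTS, benzene, 50 °C
Reagents that add atoms: none
Why: Glycol cleavage opens the bridge to a cis-1,3-dialdehyde, which is reduced at once to the diol before its α-centres can epimerise. Only the hydroxymethyl on C8 can reach the ester through a six-membered ring, so acid-catalysed lactonisation tells the two ends apart.

Step 7
Reactants: 14 hydroxy lactone
Product: 15 tert-butyldiphenylsilyl ether of 14
Conditions: t-BuPh2SiCl, imidazole, CH2Cl2, 23 °C
Reagents that add atoms: tert-butyl(chloro)diphenylsilane, CC(C)(C)[Si](Cl)(c1ccccc1)c1ccccc1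
Why: Silylation of the only free primary alcohol gives a non-enolisable, base-stable stand-in for the C6 carboxyl.

Step 8
Reactants: 15 silyl lactone
Product: 16 2-[all-cis-4-(tert-butyldiphenylsilyloxymethyl)-2-methylidene-6-(phenylselanylmethyl)cyclohexyl]acetic acid
Conditions: PhSeNa (from (PhSe)2 and Na), THF/HMPA, 65 °C; then aq. HCl
Reagents that add atoms: diphenyl diselenide, c1ccccc1[Se][Se]c1ccccc1 (as sodium benzeneselenolate)
Why: The soft selenolate opens the lactone by SN2 attack at the O–CH2 carbon (alkyl–oxygen cleavage), which frees the C1 carboxylic acid and puts a reducible group on the C8 carbon.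

Step 9
Reactants: 16 seleno acid; 17 (E)-but-2-en-1-ol
Product: 18 (E)-but-2-en-1-yl ester of 16
Conditions: EDC·HCl, DMAP, CH2Cl2, 0 → 23 °C
Reagents that add atoms: none
Why: Steglich esterification of an unhindered acetic acid side chain; the (E)-butenyl ester is the substrate geometry needed for the Claisen step.

Step 10
Reactants: 18 seleno ester
Product: 19 (E)-but-2-en-1-yl 2-[all-cis-4-(tert-butyldiphenylsilyloxymethyl)-2-methyl-6-methylidenecyclohexyl]acetate
Conditions: Bu3SnH, AIBN, benzene, 80 °C
Reagents that add atoms: none
Why: Radical chain reduction of the primary C–Se bond gives the C8 methyl group. The primary radical has no favourable cyclisation path (only 4-exo or 5-endo onto the methylene), so hydrogen transfer should prevail.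

Step 11
Reactants: 19 butenyl ester
Product: 22 (2S,3R)-2-[all-cis-4-(tert-butyldiphenylsilyloxymethyl)-2-methyl-6-methylidenecyclohexyl]-3-methylpent-4-en-1-ol (new C1 and C2 as in the target), via silyl ketene acetal 20 (not isolated), via trimethylsilyl ester 21 (not isolated)
Conditions: LiN(i-Pr)2, THF, −78 °C; Me3SiCl/Et3N, −78 → 50 °C; then LiAlH4, 0 °C
Reagents that add atoms: none
Why: Ireland–Claisen rearrangement: kinetic enolisation in THF gives the ketene acetal with the ring carbon cis to the butenyloxy oxygen, and the chair transition state with the (E)-butenyl group gives the anti C1/C2 pair. With C8a–H eclipsing the ketene acetal double bond, the allyl unit should bond on the flank of the sp2 carbon C4a and away from C8 with its methyl group, which is the target configuration. LiAlH4 then reduces the silyl ester so that no ester is present in step 14.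

Step 12
Reactants: 22 primary alcohol
Product: 23 triethylsilyl ether of 22
Conditions: Et3SiCl, imidazole, CH2Cl2, 0 °C
Reagents that add atoms: chlorotriethylsilane, CC[Si](Cl)(CC)CC
Why: Silylation stops the C1 hydroxymethyl from steering the peracid to the β face or opening the epoxide, and sets up the direct oxidation of step 17.

Step 13
Reactants: 23 diene
Product: 24 spiro-epoxide of 23 at C4a (1-oxaspiro[2.5]octane; oxygen α, CH2 β)
Conditions: mCPBA, NaHCO3, CH2Cl2, −20 → 0 °C
Reagents that add atoms: 3-chloroperoxybenzoic acid, OOC(=O)c1cccc(Cl)c1
Why: Prilezhaev epoxidation is much faster at the 1,1-disubstituted methylene than at the monosubstituted vinyl group. Allylic strain holds the C8a branch axial on the β face, so the peracid should attack from the open α face, placing oxygen α and the future C4 β.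

Step 14
Reactants: 24 epoxide
Product: 26 tertiary vinyl carbinol (C4a–OH α, C4a–CH=CH2 β; silyl ethers unchanged), via sulfonium alkoxide 25 (not isolated)
Conditions: (CH3)3S+ I−, n-BuLi, THF, −10 → 23 °C
Reagents that add atoms: trimethylsulfonium iodide, C[S+](C)C.[I-]
Why: Dimethylsulfonium methylide opens the epoxide at its CH2 carbon, and a second equivalent forms the ylide of the resulting sulfonium salt, which eliminates dimethyl sulfide. This one-carbon homologation of an epoxide to an allylic alcohol leaves C4a untouched, and no ester is present to compete.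

Step 15
Reactants: 26 diene
Product: 27 cis-decalin: 1-(triethylsilyloxymethyl)-6-(tert-butyldiphenylsilyloxymethyl)-2,8-dimethyl-1,2,4a,5,6,7,8,8a-octahydronaphthalen-4a-ol (decalin locants, configuration of the target)
Conditions: second-generation Grubbs catalyst (H2IMes)(PCy3)Cl2Ru=CHPh (5 mol%), CH2Cl2 (5 mM), 40 °C
Reagents that add atoms: none
Why: Ring-closing metathesis of two terminal vinyl groups held cis on ring B closes the six-membered ring A at C3=C4 with loss of ethene; the free allylic hydroxyl is tolerated.

Step 16
Reactants: 27 tertiary alcohol
Product: 28 4a-O-triethylsilyl ether of 27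
Conditions: Et3SiOTf, 2,6-lutidine, CH2Cl2, −78 → 0 °C
Reagents that add atoms: triethylsilyl trifluoromethanesulfonate, CC[Si](CC)(CC)OS(=O)(=O)C(F)(F)F
Why: Silylation of the tertiary alcohol prevents lactol formation with the C1 aldehyde and quenching of the enolate in step 22; the buffered triflate should not ionise the allylic carbinol.

Step 17
Reactants: 28 bis(triethylsilyl) ether
Product: 29 decalin C1 aldehyde (C4a–OSiEt3, C6–CH2OSiPh2t-Bu)
Conditions: (COCl)2, DMSO, CH2Cl2, −78 → −40 °C; then i-Pr2NEt, −78 → 0 °C
Reagents that add atoms: none
Why: Under Swern conditions a primary triethylsilyl ether is cleaved and oxidised directly to the aldehyde, while the tertiary triethylsilyl and the tert-butyldiphenylsilyl ethers remain; the hindered base and low temperature should keep C1 from epimerising.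

Step 18
Reactants: 30 (E)-oct-2-en-1-ol
Product: 31 methyl (E)-oct-2-en-1-yl carbonate
Conditions: ClCO2Me, pyridine, CH2Cl2, 0 °C
Reagents that add atoms: methyl chloroformate, COC(=O)Cl
Why: Acylation of the allylic alcohol gives a leaving group that releases its own base (methoxide) on ionisation.

Step 19
Reactants: 31 allylic carbonate; 32 dimethyl malonate
Product: 33 dimethyl 2-[(3S)-oct-1-en-3-yl]propanedioate
Conditions: [Ir(cod)Cl]2 (2 mol%), O,O′-(1,1′-binaphthalene-2,2′-diyl) N,N-bis(1-phenylethyl)phosphoramidite (4 mol%), 1,5,7-triazabicyclo[4.4.0]dec-5-ene (8 mol%), THF, 23 °C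
Reagents that add atoms: none
Why: Iridium-catalysed allylic alkylation of a linear alkyl-substituted allylic carbonate with a malonate gives the branched product; the chiral phosphoramidite sets the side-chain stereocentre at the substituted allyl terminus.

Step 20
Reactants: 33 malonate; 34 2-bromoacetamide
Product: 36 methyl 3-[(3S)-oct-1-en-3-yl]-2,5-dioxopyrrolidine-3-carboxylate (both C3 epimers), via acyclic amide 35 (not isolated)
Conditions: NaH (2.2 equiv), DMF, 0 → 60 °C; then aq. NH4Cl
Reagents that add atoms: none
Why: The malonate anion is alkylated by the α-bromo amide, and the amide anion then closes the five-membered imide on one of the geminal esters; the new ring centre is not controlled and is erased later.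

Step 21
Reactants: 36 imide ester
Product: 37 3-[(3S)-oct-1-en-3-yl]pyrrolidine-2,5-dione (both C3 epimers)
Conditions: LiCl, DMSO/H2O, 140 °C
Reagents that add atoms: none
Why: Krapcho dealkoxycarbonylation of the doubly activated ester; the side-chain centre is β to the carbonyls and is not affected.

Step 22
Reactants: 29 decalin aldehyde; 37 succinimide
Product: 39 aldol adduct, 3-[hydroxy(decalin-1-yl)methyl]-4-[(3S)-oct-1-en-3-yl]pyrrolidine-2,5-dione with the silyl ethers of 29 (diastereomers at the carbinol and both imide ring carbons), via dilithio imide 38 (not isolated)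
Conditions: 37 (1.6 equiv), LiN(i-Pr)2 (2.1 equiv per 37), THF, −78 → 0 → −78 °C; then 29, −78 °C; aq. NH4Cl
Reagents that add atoms: none
Why: An N-unsubstituted imide gives an N,C-dianion with two equivalents of amide base, the carbanion forming at the less hindered CH2; its aldol addition to the aldehyde makes the bond between the acyl carbon and the imide. The three new centres need no control because steps 24 and 26 remove them.

Step 23
Reactants: 39 aldol adduct
Product: 40 triol (free C4a–OH, C6–CH2OH and secondary carbinol)
Conditions: HF·pyridine, pyridine, THF, 0 → 23 °C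
Reagents that add atoms: none
Why: Buffered fluoride removes the tertiary triethylsilyl and the primary tert-butyldiphenylsilyl ethers without the base that could trigger a retro-aldol or the acid that could ionise the C4a carbinol.

Step 24
Reactants: 40 triol
Product: 41 keto aldehyde (3-acylsuccinimide with C6–CHO)
Conditions: Dess–Martin periodinane, NaHCO3, CH2Cl2, 0 → 23 °C
Reagents that add atoms: none
Why: One reagent oxidises the secondary carbinol to the ketone and the primary alcohol to the aldehyde; the tertiary alcohol and the imide N–H are inert.

Step 25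
Reactants: 41 keto aldehyde
Product: 42 keto acid (3-acyl-4-alkylsuccinimide with free C6–CO2H and C4a–OH)
Conditions: NaClO2, NaH2PO4, 2-methylbut-2-ene, t-BuOH/H2O, 0 °C
Reagents that add atoms: sodium chlorite, [Na+].[O-]Cl=O
Why: Pinnick oxidation converts the aldehyde to the acid; the large excess of alkene scavenger should protect the alkenes and the enolised acylimide from hypochlorite. The equatorial C6 configuration is the stable one.

Step 26
Reactants: 42 keto acid
Product: 44 (2R,4S,4aR,5S,6R,8aR)-8a-hydroxy-4,6-dimethyl-5-({4-[(3S)-oct-1-en-3-yl]-2,5-dioxo-2,5-dihydro-1H-pyrrol-3-yl}carbonyl)-1,2,3,4,4a,5,6,8a-octahydronaphthalene-2-carboxylic acid, via selenide 43 (not isolated)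
Conditions: PhSeCl, pyridine, CH2Cl2, −40 → 0 °C; then H2O2 (30% aq.), 0 °C
Reagents that add atoms: none
Why: The enol of the acylimide is selenated at its doubly activated carbon, anti to the side chain and therefore syn to the neighbouring ring hydrogen. Oxidation gives a selenoxide that eliminates at or below room temperature, and the only β-hydrogen is the one that gives the maleimide double bond. The conditions are close to neutral, so the side-chain methine should keep its configuration.

## Compound list

1 | cyclopenta-1,3-diene | C1=CCC=C1 | starting material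
2 | 1,1,3,3-tetrabromopropan-2-one | O=C(C(Br)Br)C(Br)Br | starting material
3 | 2,4-dibromobicyclo[3.2.1]oct-6-en-3-one (bromide epimers) | O=C1C(Br)[C@H]2C=C[C@@H](C1Br)C2 | intermediate
4 | bicyclo[3.2.1]oct-6-en-3-one (meso) | O=C1C[C@H]2C=C[C@@H](C1)C2 | intermediate
5 | (1R,5R)-3-(trimethylsilyloxy)bicyclo[3.2.1]octa-2,6-diene | C[Si](C)(C)OC1=C[C@@H](C=C2)C[C@@H]2C1 | intermediate
6 | methyl bromoacetate | COC(=O)CBr | starting material
7 | lithium (1R,5R)-bicyclo[3.2.1]octa-2,6-dien-3-olate | [Li]OC1=C[C@@H](C=C2)C[C@@H]2C1 | intermediate
8 | methyl 2-[(1R,2R,5R)-3-oxobicyclo[3.2.1]oct-6-en-2-yl]acetate (axial side chain) | COC(=O)C[C@@H]1[C@@H](C=C2)C[C@@H]2CC1=O | intermediate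
9 | methyl 2-[(1R,2S,5R)-3-oxobicyclo[3.2.1]oct-6-en-2-yl]acetate (equatorial side chain) | COC(=O)C[C@H]1[C@@H](C=C2)C[C@@H]2CC1=O | intermediate
10 | methyl 2-[(1R,2S,5R)-3-methylidenebicyclo[3.2.1]oct-6-en-2-yl]acetate | COC(=O)C[C@H]1[C@@H](C=C2)C[C@@H]2CC1=C | intermediate
11 | exo,exo-6,7-diol of 10 | COC(=O)C[C@H]1[C@@H]([C@H](O)[C@@H]2O)C[C@@H]2CC1=C | intermediate
12 | methyl 2-(all-cis-2,4-diformyl-6-methylidenecyclohexyl)acetate | COC(=O)C[C@H]1[C@@H](C=O)C[C@@H](C=O)CC1=C | intermediate
13 | methyl 2-[all-cis-2,4-bis(hydroxymethyl)-6-methylidenecyclohexyl]acetate | COC(=O)C[C@H]1[C@@H](CO)C[C@@H](CO)CC1=C | intermediate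
14 | cis-fused 7-(hydroxymethyl)-5-methylidenehexahydro-1H-isochromen-3(4H)-one | O=C1C[C@H]2[C@@H](CO1)C[C@@H](CO)CC2=C | intermediate
15 | tert-butyldiphenylsilyl ether of 14 | O=C1C[C@H]2[C@@H](CO1)C[C@@H](CO[Si](c3ccccc3)(c3ccccc3)C(C)(C)C)CC2=C | intermediate
16 | 2-[all-cis-4-(tert-butyldiphenylsilyloxymethyl)-2-methylidene-6-(phenylselanylmethyl)cyclohexyl]acetic acid | OC(=O)C[C@H]1[C@@H](C[Se]c2ccccc2)C[C@@H](CO[Si](c2ccccc2)(c2ccccc2)C(C)(C)C)CC1=C | intermediate
17 | (E)-but-2-en-1-ol | C/C=C/CO | starting material
18 | (E)-but-2-en-1-yl ester of 16 | C/C=C/COC(=O)C[C@H]1[C@@H](C[Se]c2ccccc2)C[C@@H](CO[Si](c2ccccc2)(c2ccccc2)C(C)(C)C)CC1=C | intermediate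
19 | (E)-but-2-en-1-yl 2-[all-cis-4-(tert-butyldiphenylsilyloxymethyl)-2-methyl-6-methylidenecyclohexyl]acetate | C/C=C/COC(=O)C[C@H]1[C@@H](C)C[C@@H](CO[Si](c2ccccc2)(c2ccccc2)C(C)(C)C)CC1=C | intermediate
20 | trimethylsilyl ketene acetal of 19 (ring carbon cis to the butenyloxy oxygen) | C/C=C/CO/C(O[Si](C)(C)C)=C\[C@H]1[C@@H](C)C[C@@H](CO[Si](c2ccccc2)(c2ccccc2)C(C)(C)C)CC1=C | intermediate
21 | trimethylsilyl (2S,3R)-2-[all-cis-4-(tert-butyldiphenylsilyloxymethyl)-2-methyl-6-methylidenecyclohexyl]-3-methylpent-4-enoate | C[Si](C)(C)OC(=O)[C@@H]([C@H](C)C=C)[C@H]1[C@@H](C)C[C@@H](CO[Si](c2ccccc2)(c2ccccc2)C(C)(C)C)CC1=C | intermediate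
22 | (2S,3R)-2-[all-cis-4-(tert-butyldiphenylsilyloxymethyl)-2-methyl-6-methylidenecyclohexyl]-3-methylpent-4-en-1-ol | OC[C@@H]([C@H](C)C=C)[C@H]1[C@@H](C)C[C@@H](CO[Si](c2ccccc2)(c2ccccc2)C(C)(C)C)CC1=C | intermediate
23 | triethylsilyl ether of 22 | CC[Si](CC)(CC)OC[C@@H]([C@H](C)C=C)[C@H]1[C@@H](C)C[C@@H](CO[Si](c2ccccc2)(c2ccccc2)C(C)(C)C)CC1=C | intermediate
24 | C4a spiro-epoxide of 23 (oxygen α) | CC[Si](CC)(CC)OC[C@@H]([C@H](C)C=C)[C@H]1[C@@H](C)C[C@@H](CO[Si](c2ccccc2)(c2ccccc2)C(C)(C)C)C[C@@]1(O3)C3 | intermediate
25 | γ-oxido dimethylsulfonium betaine from 24 | CC[Si](CC)(CC)OC[C@@H]([C@H](C)C=C)[C@H]1[C@@H](C)C[C@@H](CO[Si](c2ccccc2)(c2ccccc2)C(C)(C)C)C[C@@]1([O-])CC[S+](C)C | intermediate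
26 | tertiary vinyl carbinol (C4a–OH α, vinyl β) | CC[Si](CC)(CC)OC[C@@H]([C@H](C)C=C)[C@H]1[C@@H](C)C[C@@H](CO[Si](c2ccccc2)(c2ccccc2)C(C)(C)C)C[C@@]1(O)C=C | intermediate
27 | 1-(triethylsilyloxymethyl)-6-(tert-butyldiphenylsilyloxymethyl)-2,8-dimethyl-1,2,4a,5,6,7,8,8a-octahydronaphthalen-4a-ol (decalin locants) | CC[Si](CC)(CC)OC[C@@H]1[C@H]2[C@@H](C)C[C@@H](CO[Si](c3ccccc3)(c3ccccc3)C(C)(C)C)C[C@@]2(O)C=C[C@H]1C | intermediate
28 | 4a-O-triethylsilyl ether of 27 | CC[Si](CC)(CC)OC[C@@H]1[C@H]2[C@@H](C)C[C@@H](CO[Si](c3ccccc3)(c3ccccc3)C(C)(C)C)C[C@@]2(O[Si](CC)(CC)CC)C=C[C@H]1C | intermediate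
29 | decalin-1-carbaldehyde (4a-OSiEt3, 6-CH2OSiPh2t-Bu, 2,8-dimethyl; decalin locants) | O=C[C@@H]1[C@H]2[C@@H](C)C[C@@H](CO[Si](c3ccccc3)(c3ccccc3)C(C)(C)C)C[C@@]2(O[Si](CC)(CC)CC)C=C[C@H]1C | intermediate
30 | (E)-oct-2-en-1-ol | CCCCC/C=C/CO | starting material
31 | methyl (E)-oct-2-en-1-yl carbonate | CCCCC/C=C/COC(=O)OC | intermediate
32 | dimethyl malonate | COC(=O)CC(=O)OC | starting material
33 | dimethyl 2-[(3S)-oct-1-en-3-yl]propanedioate | C=C[C@H](CCCCC)C(C(=O)OC)C(=O)OC | intermediate
34 | 2-bromoacetamide | NC(=O)CBr | starting material
35 | dimethyl 2-(2-amino-2-oxoethyl)-2-[(3S)-oct-1-en-3-yl]propanedioate | C=C[C@H](CCCCC)C(CC(N)=O)(C(=O)OC)C(=O)OC | intermediate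
36 | methyl 3-[(3S)-oct-1-en-3-yl]-2,5-dioxopyrrolidine-3-carboxylate (C3 epimers) | C=C[C@H](CCCCC)C1(C(=O)OC)CC(=O)NC1=O | intermediate
37 | 3-[(3S)-oct-1-en-3-yl]pyrrolidine-2,5-dione (C3 epimers) | C=C[C@H](CCCCC)C1CC(=O)NC1=O | intermediate
38 | N,C4-dilithio derivative of 37 | C=C[C@H](CCCCC)C1C=C(O[Li])N([Li])C1=O | intermediate
39 | aldol adduct of 29 and 37 (diastereomers at carbinol and imide ring carbons) | C=C[C@H](CCCCC)C1C(C(O)[C@@H]2[C@H]3[C@@H](C)C[C@@H](CO[Si](c4ccccc4)(c4ccccc4)C(C)(C)C)C[C@@]3(O[Si](CC)(CC)CC)C=C[C@H]2C)C(=O)NC1=O | intermediate
40 | desilylated triol of 39 | C=C[C@H](CCCCC)C1C(C(O)[C@@H]2[C@H]3[C@@H](C)C[C@@H](CO)C[C@@]3(O)C=C[C@H]2C)C(=O)NC1=O | intermediate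
41 | keto aldehyde (3-acylsuccinimide, C6–CHO) | C=C[C@H](CCCCC)C1C(C(=O)[C@@H]2[C@H]3[C@@H](C)C[C@@H](C=O)C[C@@]3(O)C=C[C@H]2C)C(=O)NC1=O | intermediate
42 | keto acid (3-acyl-4-alkylsuccinimide, C6–CO2H) | C=C[C@H](CCCCC)C1C(C(=O)[C@@H]2[C@H]3[C@@H](C)C[C@@H](C(=O)O)C[C@@]3(O)C=C[C@H]2C)C(=O)NC1=O | intermediate
43 | α-phenylselanyl derivative of 42 | C=C[C@H](CCCCC)C1C([Se]c4ccccc4)(C(=O)[C@@H]2[C@H]3[C@@H](C)C[C@@H](C(=O)O)C[C@@]3(O)C=C[C@H]2C)C(=O)NC1=O | intermediate
44 | CNP0326775.3 | C=C[C@H](CCCCC)C1=C(C(=O)[C@@H]2[C@H]3[C@@H](C)C[C@@H](C(=O)O)C[C@@]3(O)C=C[C@H]2C)C(=O)NC1=O | target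

## Step count and least certain steps

Total: 26 steps. Longest linear sequence: 22 steps (steps 1–17, then 22–26); the imide fragment takes 4 steps (18–21).

Step 1 (key step). The likely failure is loss of material by reduction of the bromoketone without capture, by double addition, and by dimerisation of the diene, because the cation is generated on a metal surface while the diene slowly dimerises. Fallback: from 1, 2-methoxyallyl bromide is ionised with AgOCOCF3/Na2CO3 in the presence of the diene, a (4+3) cycloaddition that needs no reduction and gives racemic 3-methoxybicyclo[3.2.1]octa-2,6-diene F1; dilute aqueous acid hydrolyses the enol ether and the route is rejoined at 4.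

Step 11. The likely failure is poor facial selectivity at C1 (and, less likely, erosion of enolate geometry). The bias comes only from the difference between an sp2 carbon and a methyl-bearing sp3 carbon flanking C8a, and the wrong face would invert C1 and C2 together. Fallback: from 19, stereocontrol is moved from substrate to reagent. Enolisation with a C2-symmetric 2-bromo-4,5-diphenyl-1,3-bis(arylsulfonyl)-1,3,2-diazaborolidine and Et3N in CH2Cl2 at −78 °C gives a chiral boron ketene acetal, whose rearrangement gives (2S,3R)-2-[all-cis-4-(tert-butyldiphenylsilyloxymethyl)-2-methyl-6-methylidenecyclohexyl]-3-methylpent-4-enoic acid F5; LiAlH4 reduction rejoins the route at 22.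

Step 5. The likely failure is loss of chemoselectivity, with the osmium reagent also oxidising the exocyclic methylene, since the rate gap between the strained ring alkene and a 1,1-disubstituted alkene is finite. Fallback: from 9, the ketone is kept through the cleavage as its ethylene ketal, methyl 2-[(1R,2S,5R)-spiro[bicyclo[3.2.1]oct-6-ene-3,2′-[1,3]dioxolan]-2-yl]acetate F2 (ethylene glycol, PPTS, benzene, reflux). Ozonolysis with NaBH4 work-up and PPTS lactonisation give the ketal hydroxy lactone F3. Brief hydrolysis (PPTS, acetone/H2O) gives the keto hydroxy lactone F4, which is methylenated without base (Zn, CH2Br2, TiCl4) to rejoin the route at 14.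

Step 22. The likely failures are proton transfer instead of addition (enolisation of the hindered α-branched aldehyde, or metalation of the imide at its substituted α-carbon) and retro-aldol on warming, because both partners are crowded at the reacting carbons and the dianion is strongly basic. Fallback: from 37, Me3SiOTf/Et3N gives 1-(trimethylsilyl)-2,5-bis(trimethylsilyloxy)-3-[(3S)-oct-1-en-3-yl]pyrrole F6; its Mukaiyama aldol addition to 29 with BF3·OEt2 at −78 °C occurs at the unsubstituted ring carbon under non-basic conditions, and aqueous work-up rejoins the route at 39.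

Step 26. The likely failures are addition of the electrophilic selenium reagent or of benzeneselenenic acid to the ring A alkene or the vinyl group, and epimerisation or double-bond migration at the side-chain methine once the maleimide exists, since that hydrogen is doubly allylic and vinylogous to the imide. Fallback: from 42, N-bromosuccinimide in CH2Cl2 at 0 °C brominates the same doubly activated carbon to give the α-bromo acylsuccinimide F7; dehydrobromination with Et3N at −20 °C, quenched cold, gives 44.

## Further compounds

F1 | step 1 | 3-methoxybicyclo[3.2.1]octa-2,6-diene (racemic; one enantiomer drawn) | COC1=C[C@@H](C=C2)C[C@@H]2C1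
F2 | step 5 | methyl 2-[(1R,2S,5R)-spiro[bicyclo[3.2.1]oct-6-ene-3,2′-[1,3]dioxolan]-2-yl]acetate | COC(=O)C[C@H]1[C@@H](C=C2)C[C@@H]2CC13OCCO3
F3 | step 5 | ethylene ketal of cis-fused 7-(hydroxymethyl)hexahydro-1H-isochromene-3,5(4H)-dione at C5 | O=C1C[C@H]2[C@@H](CO1)C[C@@H](CO)CC23OCCO3
F4 | step 5 | cis-fused 7-(hydroxymethyl)hexahydro-1H-isochromene-3,5(4H)-dione | O=C1C[C@H]2[C@@H](CO1)C[C@@H](CO)CC2=O
F5 | step 11 | (2S,3R)-2-[all-cis-4-(tert-butyldiphenylsilyloxymethyl)-2-methyl-6-methylidenecyclohexyl]-3-methylpent-4-enoic acid | OC(=O)[C@@H]([C@H](C)C=C)[C@H]1[C@@H](C)C[C@@H](CO[Si](c2ccccc2)(c2ccccc2)C(C)(C)C)CC1=C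
F6 | step 22 | 1-(trimethylsilyl)-2,5-bis(trimethylsilyloxy)-3-[(3S)-oct-1-en-3-yl]pyrrole | C=C[C@H](CCCCC)c1cc(O[Si](C)(C)C)n([Si](C)(C)C)c1O[Si](C)(C)C
F7 | step 26 | α-bromo derivative of 42 | C=C[C@H](CCCCC)C1C(Br)(C(=O)[C@@H]2[C@H]3[C@@H](C)C[C@@H](C(=O)O)C[C@@]3(O)C=C[C@H]2C)C(=O)NC1=O
A1 | alternative 1 | (Z)-iodoalkenyl keto diester (ring B cyclohexanone with the C1–C4 chain on C8a) | COC(=O)[C@@H]([C@H](C)/C=C\I)[C@H]1[C@@H](C)C[C@@H](C(=O)OCC[Si](C)(C)C)CC1=O
A2 | alternative 1 | cis-decalin 4a-hydroxy diester | COC(=O)[C@@H]1[C@H]2[C@@H](C)C[C@@H](C(=O)OCC[Si](C)(C)C)C[C@@]2(O)C=C[C@H]1C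
A3 | alternative 2 | 4-hydroxy-2,6-dimethyl-4-[(1Z,3S)-3-methyl-5-oxopent-1-en-1-yl]cyclohexa-2,5-dien-1-one | O=CC[C@H](C)/C=C\C1(O)C=C(C)C(=O)C(C)=C1
A4 | alternative 2 | cis-fused 4a-hydroxy decalin with C1 aldehyde, C7 ketone and C5=C6 enone | O=C[C@@H]1[C@H]2[C@@H](C)C(=O)C(C)=C[C@@]2(O)C=C[C@H]1C
A5 | alternative 3 | bicyclo[3.2.1]oct-6-en-1-ol with the etheno bridge between C4a and C6 and the C1–C3 chain on C8a | COC(=O)[C@@H]([C@H](C)C=C)[C@H]1[C@@H](C)C[C@@H]2C[C@@]1(O)C=C2
A6 | alternative 3 | cis-decalin hydroxy ester with a vinyl group on C6 | COC(=O)[C@@H]1[C@H]2[C@@H](C)C[C@@H](C=C)C[C@@]2(O)C=C[C@H]1C
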